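**Strategy**

Ring C, the cyclohexadienone, is a cyclised polyketide: its acetyl-bearing carbon C2 is the central carbon of a 1,3-diketone, and its neighbour C3, the enol carbon beside the quaternary C4, sits at the carboxylic acid oxidation level. Ring C is therefore closed by a magnesium-templated intramolecular Claisen condensation that joins C2 to C3 in an open-chain 2,2-disubstituted 3,5,7-trioxooctanoate, whose quaternary stereocentre, set earlier by asymmetric phase-transfer geranylation of a mixed methylmalonate, cannot enolise and is carried through intact. The resulting acylfilicinic acid is then linked through a methylene to C6 of the 8-butanoyl-5,7-dihydroxychromene (rings A and B) by ortho-quinone methide Michael addition.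

Key step: step 6

Remark on tautomers: ring C is written throughout as the enol tautomer of the target SMILES (C1 carbonyl, C2 acetyl, C3 and C5 hydroxyl, C4 quaternary, C6 bearing the methylene). All its tautomers are one compound, and C4 is (R) in this form.

Assumption: the (S,S) spiro ammonium catalyst of step 3 is taken to give the (2S)-malonate 5, by analogy with its behaviour towards other allylic and benzylic bromides. If geranyl bromide showed the opposite sense, the (R,R) catalyst would be used and nothing else would change.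

**Route**

Step 1
Reactants: 1 2,2,5-trimethyl-1,3-dioxane-4,6-dione (methyl Meldrum's acid)
Product: 2 3-tert-butoxy-2-methyl-3-oxopropanoic acid (racemic)
Conditions: t-BuOH, reflux
Reagents that add atoms: tert-butanol, CC(C)(C)O
Why: Alcoholysis of the cyclic acylal (Meldrum's acid ring opening) by attack of tert-butanol at one carbonyl with loss of acetone should give the malonic half ester directly; its stereocentre is enolisable and stays racemic.

Step 2
Reactants: 2 3-tert-butoxy-2-methyl-3-oxopropanoic acid
Product: 3 1-tert-butyl 3-(2,2-diphenylethyl) 2-methylpropanedioate (racemic)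
Conditions: Ph2CHCH2OH, DCC, DMAP (cat.), CH2Cl2, 0 °C → rt
Reagents that add atoms: 2,2-diphenylethanol, OCC(c1ccccc1)c1ccccc1
Why: Steglich esterification (carbodiimide activation, DMAP acyl transfer) should join the acid to the primary alcohol without touching the tert-butyl ester.

Step 3
Reactants: 3 1-tert-butyl 3-(2,2-diphenylethyl) 2-methylpropanedioate; 4 geranyl bromide, (2E)-1-bromo-3,7-dimethylocta-2,6-diene
Product: 5 1-tert-butyl 3-(2,2-diphenylethyl) (2S)-2-[(2E)-3,7-dimethylocta-2,6-dien-1-yl]-2-methylpropanedioate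
Conditions: (S,S)-3,4,5-trifluorophenyl-NAS bromide (N-spiro bis(binaphthyl)ammonium bromide, 5 mol %), 50% aq. KOH, toluene, −40 °C
Reagents that add atoms: none
Why: Asymmetric phase-transfer alkylation: the enolate of 3 enters toluene as a tight ion pair with the C2-symmetric ammonium cation, which shields one enolate face because the two ester groups differ strongly in size, and SN2 attack on the primary allylic bromide should set the quaternary centre as (S) and keep the E alkene.

Step 4
Reactants: 5 1-tert-butyl 3-(2,2-diphenylethyl) (2S)-2-[(2E)-3,7-dimethylocta-2,6-dien-1-yl]-2-methylpropanedioate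
Product: 7 (2R)-2-[(2E)-3,7-dimethylocta-2,6-dien-1-yl]-3-(2,2-diphenylethoxy)-2-methyl-3-oxopropanoic acid, via trimethylsilyl ester 6 (not isolated)
Conditions: TMSOTf, 2,6-lutidine, CH2Cl2, 0 °C; pH 4 aqueous phosphate work-up
Reagents that add atoms: trimethylsilyl trifluoromethanesulfonate (TMSOTf), C[Si](C)(C)OS(=O)(=O)C(F)(F)F, which puts the silyl group on intermediate 6 only
Why: Silyl triflate cleavage of a tert-butyl ester: O-silylation of the ester carbonyl, loss of the tert-butyl cation as isobutene under lutidine buffering and hydrolysis of the silyl ester on work-up should free the acid without a Brønsted acid meeting the geranyl alkenes, and the primary ester cannot ionise; the descriptor changes from S to R only because the priorities change.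

Step 5
Reactants: 7 (2R)-2-[(2E)-3,7-dimethylocta-2,6-dien-1-yl]-3-(2,2-diphenylethoxy)-2-methyl-3-oxopropanoic acid; 8 pentane-2,4-dione (acetylacetone)
Product: 11 2,2-diphenylethyl (2R)-2-[(2E)-3,7-dimethylocta-2,6-dien-1-yl]-2-methyl-3,5,7-trioxooctanoate, via acyl imidazolide 9 (not isolated), via dilithio acetylacetone 10 (not isolated)
Conditions: 7, CDI (1.2 equiv), THF, 25 °C; then added to 10 [8 (3 equiv), LiN(iPr)2 (6 equiv), THF, 0 °C] at −78 °C, warmed to −20 °C; aq. NH4Cl
Reagents that add atoms: 1,1'-carbonyldiimidazole (CDI), O=C(n1ccnc1)n1ccnc1, which puts the imidazolyl group on intermediate 9 only; LiN(iPr)2, [Li+].CC(C)[N-]C(C)C, which puts lithium on intermediate 10 only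
Why: C-Acylation of a β-diketone dianion: the terminal, more basic carbanion of 10 should attack the acyl imidazolide far faster than the hindered alkyl ester, and the excess dianion takes up the acidic protons of imidazole and of the product triketone.

Step 6
Reactants: 11 2,2-diphenylethyl (2R)-2-[(2E)-3,7-dimethylocta-2,6-dien-1-yl]-2-methyl-3,5,7-trioxooctanoate
Product: 13 (4R)-2-acetyl-4-[(2E)-3,7-dimethylocta-2,6-dien-1-yl]-3,5-dihydroxy-4-methylcyclohexa-2,5-dien-1-one, via methyl triketo ester 12 (not isolated)
Conditions: Mg(OMe)2 (4 equiv), MeOH, 25 → 60 °C; cold 1 M HCl work-up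
Reagents that add atoms: methanol (as Mg(OMe)2 in MeOH), CO, which puts the methoxy group on intermediate 12 only
Why: Mg(OMe)2 turns 11 into the magnesium chelate of its 5,7-diketone and exchanges the diphenylethyl for the methyl ester (12); the chelated carbon C6, flanked by the C5 and C7 carbonyls, then adds to the ester carbonyl C1 and methoxide leaves, so the C6–C1 bond closes ring C and these two atoms become its C2 and C3. This is an intramolecular Claisen (Dieckmann-type) condensation, the laboratory form of the polyketide Claisen cyclisation by which 3,5,7-triketo esters give acylphloroglucinols. The six-membered ring closes in the 6-exo-trig mode at the ester carbonyl (6-(enolendo)-exo-trig with respect to the C5–C6 enolate). No stereocentre is formed: no bond to the quaternary carbon is made or broken and it has no hydrogen, so its configuration is kept and it becomes (4R)-C4 of ring C. The step needs C- over O-acylation and Claisen over aldol closure: an enol lactone from O-acylation is reopened by methoxide whereas the C-acylated product is withdrawn as the salt of a strongly acidic triketone, attack by C4 would give a four-membered ring, and the quaternary C2 removes the aldol route to a resorcylate that is open to unsubstituted triketo esters. Magnesium also keeps the C3 ketone enolised, which guards the C2–C3 bond of the chain against retro-Claisen cleavage.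

Step 7
Reactants: 14 phloroglucinol (benzene-1,3,5-triol); 15 butanoyl chloride
Product: 16 1-(2,4,6-trihydroxyphenyl)butan-1-one
Conditions: AlCl3 (3.5 equiv), PhNO2, CH2Cl2, 0 → 45 °C; aq. HCl
Reagents that add atoms: none
Why: Friedel–Crafts C-acylation of the electron-rich triol; the chelated ketone deactivates the ring, so monoacylation is expected.

Step 8
Reactants: 16 1-(2,4,6-trihydroxyphenyl)butan-1-one; 17 3-methylbut-2-enal
Product: 19 1-(5,7-dihydroxy-2,2-dimethyl-2H-chromen-8-yl)butan-1-one, via ortho-quinone methide 18 (not isolated)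
Conditions: 17 (1.1 equiv), ethylenediammonium diacetate (10 mol %), toluene, 110 °C
Reagents that add atoms: none
Why: Knoevenagel-type condensation of the enal at a ring carbon gives the oxatriene 18, whose oxa-6π-electrocyclisation closes the pyran ring (formal [3+3] chromene annulation); closure through the oxygen next to the acyl group gives the 8-acyl isomer, to be separated by chromatography from the 6-acyl isomer that closure through the para oxygen would give.

Step 9
Reactants: 19 1-(5,7-dihydroxy-2,2-dimethyl-2H-chromen-8-yl)butan-1-one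
Product: 20 1-{6-[(dimethylamino)methyl]-5,7-dihydroxy-2,2-dimethyl-2H-chromen-8-yl}butan-1-one
Conditions: CH2(NMe2)2 (1.2 equiv), 1,4-dioxane, rt → 50 °C
Reagents that add atoms: N,N,N',N'-tetramethylmethanediamine, CN(C)CN(C)C
Why: Phenol Mannich reaction: the acidic acylphloroglucinol protonates the aminal, and the iminium ion so formed should attack C6, the only unsubstituted ring carbon, which lies between two hydroxyl groups.

Step 10
Reactants: 20 1-{6-[(dimethylamino)methyl]-5,7-dihydroxy-2,2-dimethyl-2H-chromen-8-yl}butan-1-one; 13 (4R)-2-acetyl-4-[(2E)-3,7-dimethylocta-2,6-dien-1-yl]-3,5-dihydroxy-4-methylcyclohexa-2,5-dien-1-one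
Product: 22 (4R)-2-acetyl-6-[(8-butanoyl-5,7-dihydroxy-2,2-dimethyl-2H-chromen-6-yl)methyl]-4-[(2E)-3,7-dimethylocta-2,6-dien-1-yl]-3,5-dihydroxy-4-methylcyclohexa-2,5-dien-1-one, via ortho-quinone methide 21 (not isolated)
Conditions: 1,4-dioxane, 90 °C, N2 sweep
Reagents that add atoms: none
Why: Thermal loss of dimethylamine from the ortho-hydroxybenzylamine should give the ortho-quinone methide 21, to which C6 of 13, its only nucleophilic CH, adds in a Michael reaction that restores the aromatic ring; the quaternary stereocentre is remote and unaffected.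

**Compound list**

1 | 2,2,5-trimethyl-1,3-dioxane-4,6-dione (methyl Meldrum's acid) | CC1C(=O)OC(C)(C)OC1=O | starting material
2 | 3-tert-butoxy-2-methyl-3-oxopropanoic acid (racemic) | CC(C(=O)O)C(=O)OC(C)(C)C | intermediate
3 | 1-tert-butyl 3-(2,2-diphenylethyl) 2-methylpropanedioate (racemic) | CC(C(=O)OC(C)(C)C)C(=O)OCC(c1ccccc1)c1ccccc1 | intermediate
4 | geranyl bromide, (2E)-1-bromo-3,7-dimethylocta-2,6-diene | BrC/C=C(\C)CCC=C(C)C | starting material
5 | 1-tert-butyl 3-(2,2-diphenylethyl) (2S)-2-[(2E)-3,7-dimethylocta-2,6-dien-1-yl]-2-methylpropanedioate | CC(C)(C)OC(=O)[C@@](C)(C/C=C(\C)CCC=C(C)C)C(=O)OCC(c1ccccc1)c1ccccc1 | intermediate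
6 | 1-(2,2-diphenylethyl) 3-trimethylsilyl (2S)-2-[(2E)-3,7-dimethylocta-2,6-dien-1-yl]-2-methylpropanedioate | C[Si](C)(C)OC(=O)[C@@](C)(C/C=C(\C)CCC=C(C)C)C(=O)OCC(c1ccccc1)c1ccccc1 | intermediate
7 | (2R)-2-[(2E)-3,7-dimethylocta-2,6-dien-1-yl]-3-(2,2-diphenylethoxy)-2-methyl-3-oxopropanoic acid | OC(=O)[C@@](C)(C/C=C(\C)CCC=C(C)C)C(=O)OCC(c1ccccc1)c1ccccc1 | intermediate
8 | pentane-2,4-dione (acetylacetone) | CC(=O)CC(C)=O | starting material
9 | 2,2-diphenylethyl (2R)-2-[(2E)-3,7-dimethylocta-2,6-dien-1-yl]-3-(1H-imidazol-1-yl)-2-methyl-3-oxopropanoate | O=C(n1ccnc1)[C@@](C)(C/C=C(\C)CCC=C(C)C)C(=O)OCC(c1ccccc1)c1ccccc1 | intermediate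
10 | dilithium penta-1,3-diene-2,4-diolate (dilithio acetylacetone) | [Li+].[Li+].C=C([O-])C=C(C)[O-] | intermediate
11 | 2,2-diphenylethyl (2R)-2-[(2E)-3,7-dimethylocta-2,6-dien-1-yl]-2-methyl-3,5,7-trioxooctanoate | CC(=O)CC(=O)CC(=O)[C@@](C)(C/C=C(\C)CCC=C(C)C)C(=O)OCC(c1ccccc1)c1ccccc1 | intermediate
12 | methyl (2R)-2-[(2E)-3,7-dimethylocta-2,6-dien-1-yl]-2-methyl-3,5,7-trioxooctanoate | CC(=O)CC(=O)CC(=O)[C@@](C)(C/C=C(\C)CCC=C(C)C)C(=O)OC | intermediate
13 | (4R)-2-acetyl-4-[(2E)-3,7-dimethylocta-2,6-dien-1-yl]-3,5-dihydroxy-4-methylcyclohexa-2,5-dien-1-one | O=C1C=C(O)[C@@](C)(C/C=C(\C)CCC=C(C)C)C(O)=C1C(C)=O | intermediate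
14 | phloroglucinol (benzene-1,3,5-triol) | Oc1cc(O)cc(O)c1 | starting material
15 | butanoyl chloride | CCCC(=O)Cl | starting material
16 | 1-(2,4,6-trihydroxyphenyl)butan-1-one | CCCC(=O)c1c(O)cc(O)cc1O | intermediate
17 | 3-methylbut-2-enal | CC(C)=CC=O | starting material
18 | 2-butanoyl-3,5-dihydroxy-6-(3-methylbut-2-en-1-ylidene)cyclohexa-2,4-dien-1-one | CCCC(=O)C1=C(O)C=C(O)C(=CC=C(C)C)C1=O | intermediate
19 | 1-(5,7-dihydroxy-2,2-dimethyl-2H-chromen-8-yl)butan-1-one | CCCC(=O)c1c(O)cc(O)c2C=CC(C)(C)Oc12 | intermediate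
20 | 1-{6-[(dimethylamino)methyl]-5,7-dihydroxy-2,2-dimethyl-2H-chromen-8-yl}butan-1-one | CCCC(=O)c1c(O)c(CN(C)C)c(O)c2C=CC(C)(C)Oc12 | intermediate
21 | 8-butanoyl-5-hydroxy-2,2-dimethyl-6-methylidene-2H-chromen-7(6H)-one | C=C1C(=O)C(C(=O)CCC)=C2OC(C)(C)C=CC2=C1O | intermediate
22 | (4R)-2-acetyl-6-[(8-butanoyl-5,7-dihydroxy-2,2-dimethyl-2H-chromen-6-yl)methyl]-4-[(2E)-3,7-dimethylocta-2,6-dien-1-yl]-3,5-dihydroxy-4-methylcyclohexa-2,5-dien-1-one | CCCC(=O)c1c(O)c(CC2=C(O)[C@@](C)(C/C=C(\C)CCC=C(C)C)C(O)=C(C(C)=O)C2=O)c(O)c2c1OC(C)(C)C=C2 | target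

**Summary**

Total step count: 10. Longest linear sequence: 7 steps (steps 1 to 6, then step 10); steps 7 to 9 form the chromene branch.

Steps most likely to fail:

1. Step 6. Attack on the ester carbonyl beside the quaternary carbon may be slow enough for methoxide to cleave the C2–C3 bond of the chain by retro-Claisen reaction instead. The fallback sets out from 5 and comes back at 13, and it changes the order of bond formation.
 - Saponification of the primary ester of 5 (KOH, MeOH, rt) should give the tert-butyl half ester, (2S)-3-tert-butoxy-2-[(2E)-3,7-dimethylocta-2,6-dien-1-yl]-2-methyl-3-oxopropanoic acid F1.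
 - 1-Chloro-N,N,2-trimethylprop-1-en-1-amine (CH2Cl2, 0 °C) converts F1 into the acid chloride, tert-butyl (2R)-3-chloro-2-[(2E)-3,7-dimethylocta-2,6-dien-1-yl]-2-methyl-3-oxopropanoate F2.
 - F2 C-acylates the central carbon of acetylacetone 8 (MgCl2, pyridine, CH2Cl2, 0 °C) to give the triacylmethane, tert-butyl (2S)-4-acetyl-2-[(2E)-3,7-dimethylocta-2,6-dien-1-yl]-2-methyl-3,5-dioxohexanoate F3.
 - LiN(iPr)2 (3.3 equiv, THF, −78 → 0 °C) then forms the kinetic enolate of one acetyl group, which closes ring C by Dieckmann attack on the tert-butyl ester and gives 13 with the same configuration.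
 - In this fallback the C2–C3 bond of ring C is made between two molecules and the ring closes at C5–C6 with a far more reactive nucleophile.

2. Step 5. Proton transfer to the strongly basic dianion, attack on the second ester and double acylation may consume the hindered acyl donor. The fallback sets out from 7 and comes back at 11, and it replaces the dianion by a neutral carbon nucleophile.
 - 1-Chloro-N,N,2-trimethylprop-1-en-1-amine (CH2Cl2, 0 °C) converts 7 into the acid chloride, 2,2-diphenylethyl (2S)-3-chloro-2-[(2E)-3,7-dimethylocta-2,6-dien-1-yl]-2-methyl-3-oxopropanoate F4.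
 - F4 is treated with 2,4-bis(trimethylsilyloxy)penta-1,3-diene (CH2Cl2, −78 → 20 °C), the bis-silyl dienol ether of acetylacetone, in a Mukaiyama-type acylation at its terminal carbon.
 - This gives the silyl enol ether, 2,2-diphenylethyl (2R)-2-[(2E)-3,7-dimethylocta-2,6-dien-1-yl]-2-methyl-3,5-dioxo-7-(trimethylsilyloxy)oct-6-enoate F5, which a mild aqueous work-up hydrolyses to 11.

3. Step 8. Ring closure through the oxygen para to the acyl group, and a second annulation at the other free ring carbon, may divert much of the material. The fallback sets out from 16 and comes back at 19, and it leaves only the ortho oxygen free.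
 - MOMCl and iPr2NEt (CH2Cl2, 0 °C) protect the two more reactive hydroxyl groups and leave the chelated one, giving 1-[2-hydroxy-4,6-bis(methoxymethoxy)phenyl]butan-1-one F6.
 - 3-Chloro-3-methylbut-1-yne, K2CO3, KI and CuI (cat.) in acetone at 60 °C give the aryl propargyl ether, 1-[2,4-bis(methoxymethoxy)-6-(2-methylbut-3-yn-2-yloxy)phenyl]butan-1-one F7.
 - Heating in xylene at 140 °C (aromatic Claisen rearrangement to the only free ortho carbon, [1,5]-hydrogen shift and oxa-6π closure) gives 1-[5,7-bis(methoxymethoxy)-2,2-dimethyl-2H-chromen-8-yl]butan-1-one F8 as a single regioisomer.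
 - HCl in MeOH at 40 °C removes both acetals to give 19.

Further compounds
F1 | step 6 | (2S)-3-tert-butoxy-2-[(2E)-3,7-dimethylocta-2,6-dien-1-yl]-2-methyl-3-oxopropanoic acid | CC(C)(C)OC(=O)[C@@](C)(C/C=C(\C)CCC=C(C)C)C(=O)O
F2 | step 6 | tert-butyl (2R)-3-chloro-2-[(2E)-3,7-dimethylocta-2,6-dien-1-yl]-2-methyl-3-oxopropanoate | CC(C)(C)OC(=O)[C@@](C)(C/C=C(\C)CCC=C(C)C)C(=O)Cl
F3 | step 6 | tert-butyl (2S)-4-acetyl-2-[(2E)-3,7-dimethylocta-2,6-dien-1-yl]-2-methyl-3,5-dioxohexanoate | CC(C)(C)OC(=O)[C@@](C)(C/C=C(\C)CCC=C(C)C)C(=O)C(C(C)=O)C(C)=O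
F4 | step 5 | 2,2-diphenylethyl (2S)-3-chloro-2-[(2E)-3,7-dimethylocta-2,6-dien-1-yl]-2-methyl-3-oxopropanoate | ClC(=O)[C@@](C)(C/C=C(\C)CCC=C(C)C)C(=O)OCC(c1ccccc1)c1ccccc1
F5 | step 5 | 2,2-diphenylethyl (2R)-2-[(2E)-3,7-dimethylocta-2,6-dien-1-yl]-2-methyl-3,5-dioxo-7-(trimethylsilyloxy)oct-6-enoate | CC(O[Si](C)(C)C)=CC(=O)CC(=O)[C@@](C)(C/C=C(\C)CCC=C(C)C)C(=O)OCC(c1ccccc1)c1ccccc1
F6 | step 8 | 1-[2-hydroxy-4,6-bis(methoxymethoxy)phenyl]butan-1-one | CCCC(=O)c1c(O)cc(OCOC)cc1OCOC
F7 | step 8 | 1-[2,4-bis(methoxymethoxy)-6-(2-methylbut-3-yn-2-yloxy)phenyl]butan-1-one | CCCC(=O)c1c(OC(C)(C)C#C)cc(OCOC)cc1OCOC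
F8 | step 8 | 1-[5,7-bis(methoxymethoxy)-2,2-dimethyl-2H-chromen-8-yl]butan-1-one | CCCC(=O)c1c(OCOC)cc(OCOC)c2C=CC(C)(C)Oc12
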